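The central benzene ring is treated as a masked cyclohexanetetraone: with C1 carrying the 5-prenylindol-3-yl group and C4 the indol-3-yl group, C2, C3, C5 and C6 are its four carbonyl carbons, and C1 and C4 are CH acids flanked by a ketone and an indole C3. Cutting C1–C2 and C3–C4 leads to dimethyl oxalate and an unsymmetrical 1,4-di(indol-3-yl)butane-2,3-dione that already holds both indoles and the prenyl group. One methoxide-mediated twofold Claisen condensation makes both bonds, closes the carbocycle and gives the 2,5-dihydroxy-3,6-diaryl-1,4-benzoquinone; reductive O-methylation then completes the target. The dione comes from a Horner–Wadsworth–Emmons union of two indole fragments.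

Key step: step 6

Remark: the tetrahydropyranyl acetal carried from step 3 to step 5 makes those intermediates stereoisomer mixtures (racemic acetal carbon, E/Z enol ether); they are used as such because step 5 erases both elements, and the target has no stereocentre.
Assumption: the tetrahydropyranyloxymethyl phosphonate of step 3 and the N-Boc aldehyde of step 4 are taken as catalogue reagents.

Step 1
Reactants: 1 5-bromoindole-3-acetic acid
Product: 2 methyl 2-(5-bromo-1H-indol-3-yl)acetate
Conditions: MeOH, H2SO4 (cat.), reflux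
Reagents that add atoms: methanol (CO)
Why: Fischer esterification in excess methanol under catalytic acid converts the arylacetic acid into the methyl ester that serves as acyl donor in step 3, and neither the aryl bromide nor the indole reacts under these conditions.

Step 2
Reactants: 2 methyl 2-(5-bromo-1H-indol-3-yl)acetate; 3 tributyl(3-methylbut-2-enyl)stannane
Product: 4 methyl 2-[5-(3-methylbut-2-enyl)-1H-indol-3-yl]acetate
Conditions: Pd(PPh3)4 (5 mol %), DMF, 100 °C
Reagents that add atoms: none
Why: Stille coupling: zerovalent palladium inserts into the C5–Br bond, the allylic stannane transmetalates and reductive elimination at the unsubstituted allyl terminus should give the linear 3-methylbut-2-enyl arene under neutral conditions that leave the free N–H and the ester untouched.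

Step 3
Reactants: 4 methyl 2-[5-(3-methylbut-2-enyl)-1H-indol-3-yl]acetate; 5 diethyl [(tetrahydro-2H-pyran-2-yloxy)methyl]phosphonate
Product: 6 diethyl {3-[5-(3-methylbut-2-enyl)-1H-indol-3-yl]-2-oxo-1-(tetrahydro-2H-pyran-2-yloxy)propyl}phosphonate (diastereomer mixture)
Conditions: 5 (3.3 equiv), LiN(i-Pr)2 (3.3 equiv), THF, −78 °C; then 4, −78 to −20 °C; aq. NH4Cl
Reagents that add atoms: none
Why: Claisen-type acylation of a lithiated phosphonate by an ester, the standard route to β-ketophosphonates: one equivalent of carbanion removes the indole N–H (which also lowers the acidity of the neighbouring CH2), one adds to the ester and one is consumed by the acidic product, whose enolate is thereby protected from a second addition.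

Step 4
Reactants: 6 diethyl {3-[5-(3-methylbut-2-enyl)-1H-indol-3-yl]-2-oxo-1-(tetrahydro-2H-pyran-2-yloxy)propyl}phosphonate; 7 tert-butyl 3-formyl-1H-indole-1-carboxylate
Product: 8 tert-butyl 3-{4-[5-(3-methylbut-2-enyl)-1H-indol-3-yl]-3-oxo-2-(tetrahydro-2H-pyran-2-yloxy)but-1-enyl}-1H-indole-1-carboxylate (E/Z mixture; racemic)
Conditions: LiCl, DBU, MeCN, 0 °C to rt
Reagents that add atoms: none
Why: Horner–Wadsworth–Emmons olefination under Masamune–Roush conditions: lithium chelation between P=O and C=O makes the phosphonate carbon the site deprotonated by DBU, and the N-Boc group converts the otherwise vinylogous-amide aldehyde into a reactive electrophile, so that the second carbonyl of the future dione is installed as an acetal-type enol ether (either alkene geometry is usable).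

Step 5
Reactants: 8 tert-butyl 3-{4-[5-(3-methylbut-2-enyl)-1H-indol-3-yl]-3-oxo-2-(tetrahydro-2H-pyran-2-yloxy)but-1-enyl}-1H-indole-1-carboxylate
Product: 10 1-(1H-indol-3-yl)-4-[5-(3-methylbut-2-enyl)-1H-indol-3-yl]butane-2,3-dione, via N-deprotected enol ether 9 (not isolated)
Conditions: K2CO3 (0.3 equiv), MeOH, rt; then AcOH–THF–H2O (4:2:1), 40 °C
Reagents that add atoms: none
Why: Methanolysis of the N-acylindole-type carbamate followed by acetal hydrolysis of the tetrahydropyranyl enol ether, which proceeds by C–O cleavage at the acetal carbon and needs no protonation of the alkene, should release the 1,2-dione (present largely as its enol) under acid mild enough to spare the prenyl group and the indoles.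

Step 6
Reactants: 10 1-(1H-indol-3-yl)-4-[5-(3-methylbut-2-enyl)-1H-indol-3-yl]butane-2,3-dione; 11 dimethyl oxalate
Product: 13 2,5-dihydroxy-3-(1H-indol-3-yl)-6-[5-(3-methylbut-2-enyl)-1H-indol-3-yl]-1,4-benzoquinone, via open-chain oxalyl adduct 12 (not isolated)
Conditions: NaOMe (6 equiv), MeOH–THF, argon, 0 °C to reflux; then 1 M HCl
Reagents that add atoms: none
Why: Methoxide enolises the CH2 lying between a ketone and an indole C3 (C1), and this enolate attacks one ester carbonyl of dimethyl oxalate in an intermolecular Claisen condensation, giving the open-chain adduct 12 as its stabilised tricarbonyl enolate. Enolisation of the second CH2 (C4) then allows a Dieckmann-type closure onto the remaining ester, a 6-(enolendo)-exo-trig attack that forms the only new ring and expels the second methoxide. The resulting cyclic tetraketone tautomerises to the 2,5-dihydroxy-1,4-benzoquinone, a vinylogous diacid that the base deprotonates twice, and this irreversible dianion formation should draw all the reversible acyl transfers forward. The closest known reaction type is the oxalate double Claisen condensation that turns bis(arylmethyl) ketones and 1,4-diaryl-2,3-diones into cyclic polyketones, applied here to a bis(indolylmethyl) dione. No stereocentre is created. The step needs C-acylation at C1 and C4 in preference to acylation on indole nitrogen or enolate oxygen, which is secured because N-oxalylindoles and enol oxalates are cleaved again by methoxide, because only the carbocyclic product leaves the equilibrium as its dianion, and because C1 and C4 are the only carbons activated by both a carbonyl group and an indole.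

Step 7
Reactants: 13 2,5-dihydroxy-3-(1H-indol-3-yl)-6-[5-(3-methylbut-2-enyl)-1H-indol-3-yl]-1,4-benzoquinone
Product: 15 1-(1H-indol-3-yl)-2,3,5,6-tetramethoxy-4-[5-(3-methylbut-2-enyl)-1H-indol-3-yl]benzene, via tetrahydroxybenzene 14 (not isolated)
Conditions: Na2S2O4, THF–H2O, rt, argon; then Me2SO4 (8 equiv), K2CO3 (10 equiv), acetone, reflux, argon
Reagents that add atoms: dimethyl sulfate (COS(=O)(=O)OC)
Why: Dithionite reduction of the quinone followed by fourfold Williamson ether synthesis: K2CO3 in acetone deprotonates the phenols but not the much less acidic indole N–H, so that methylation should be confined to oxygen, while exclusion of air keeps the tetrol from reoxidising.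

Compound list

1 | 5-bromoindole-3-acetic acid | OC(=O)Cc1c[nH]c2ccc(Br)cc12 | starting material
2 | methyl 2-(5-bromo-1H-indol-3-yl)acetate | COC(=O)Cc1c[nH]c2ccc(Br)cc12 | intermediate
3 | tributyl(3-methylbut-2-enyl)stannane | CCCC[Sn](CCCC)(CCCC)CC=C(C)C | starting material
4 | methyl 2-[5-(3-methylbut-2-enyl)-1H-indol-3-yl]acetate | COC(=O)Cc1c[nH]c2ccc(CC=C(C)C)cc12 | intermediate
5 | diethyl [(tetrahydro-2H-pyran-2-yloxy)methyl]phosphonate (racemic) | CCOP(=O)(OCC)COC1CCCCO1 | starting material
6 | diethyl {3-[5-(3-methylbut-2-enyl)-1H-indol-3-yl]-2-oxo-1-(tetrahydro-2H-pyran-2-yloxy)propyl}phosphonate (diastereomer mixture) | CCOP(=O)(OCC)C(OC1CCCCO1)C(=O)Cc1c[nH]c2ccc(CC=C(C)C)cc12 | intermediate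
7 | tert-butyl 3-formyl-1H-indole-1-carboxylate | CC(C)(C)OC(=O)n1cc(C=O)c2ccccc12 | starting material
8 | tert-butyl 3-{4-[5-(3-methylbut-2-enyl)-1H-indol-3-yl]-3-oxo-2-(tetrahydro-2H-pyran-2-yloxy)but-1-enyl}-1H-indole-1-carboxylate (E/Z mixture, racemic) | CC(C)(C)OC(=O)n1cc(C=C(OC2CCCCO2)C(=O)Cc2c[nH]c3ccc(CC=C(C)C)cc23)c2ccccc12 | intermediate
9 | 1-(1H-indol-3-yl)-4-[5-(3-methylbut-2-enyl)-1H-indol-3-yl]-2-(tetrahydro-2H-pyran-2-yloxy)but-1-en-3-one (E/Z mixture, racemic; not isolated) | O=C(Cc1c[nH]c2ccc(CC=C(C)C)cc12)C(OC1CCCCO1)=Cc1c[nH]c2ccccc12 | intermediate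
10 | 1-(1H-indol-3-yl)-4-[5-(3-methylbut-2-enyl)-1H-indol-3-yl]butane-2,3-dione (drawn as the diketone, expected largely as an enol) | O=C(Cc1c[nH]c2ccc(CC=C(C)C)cc12)C(=O)Cc1c[nH]c2ccccc12 | intermediate
11 | dimethyl oxalate | COC(=O)C(=O)OC | starting material
12 | methyl 6-(1H-indol-3-yl)-3-[5-(3-methylbut-2-enyl)-1H-indol-3-yl]-2,4,5-trioxohexanoate (not isolated; acylation may equally begin at the other CH2, both adducts converge on 13) | COC(=O)C(=O)C(c1c[nH]c2ccc(CC=C(C)C)cc12)C(=O)C(=O)Cc1c[nH]c2ccccc12 | intermediate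
13 | 2,5-dihydroxy-3-(1H-indol-3-yl)-6-[5-(3-methylbut-2-enyl)-1H-indol-3-yl]-1,4-benzoquinone | O=C1C(O)=C(c2c[nH]c3ccccc23)C(=O)C(O)=C1c1c[nH]c2ccc(CC=C(C)C)cc12 | intermediate
14 | 3-(1H-indol-3-yl)-6-[5-(3-methylbut-2-enyl)-1H-indol-3-yl]benzene-1,2,4,5-tetrol (not isolated) | Oc1c(O)c(-c2c[nH]c3ccc(CC=C(C)C)cc23)c(O)c(O)c1-c1c[nH]c2ccccc12 | intermediate
15 | 1-(1H-indol-3-yl)-2,3,5,6-tetramethoxy-4-[5-(3-methylbut-2-enyl)-1H-indol-3-yl]benzene | COc1c(OC)c(-c2c[nH]c3ccc(CC=C(C)C)cc23)c(OC)c(OC)c1-c1c[nH]c2ccccc12 | target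

Total step count: 7. Longest linear sequence: 7 steps (1 → 2 → 4 → 6 → 8 → 10 → 13 → 15).

Steps most likely to fail

Step 6. Base-induced self-condensation or oxidative degradation of the enolised dione may outrun acylation. Ring closure through oxygen may also fail to equilibrate to the carbocycle. The fallback gives up the condensation and builds the same quinone by the known acid-promoted addition of indoles to a haloquinone. It sets out from stannane 3, which is coupled with purchased 5-bromoindole (Pd(PPh3)4, DMF, 100 °C) to give 5-(3-methylbut-2-enyl)-1H-indole F1. Purchased indole is added to 2,5-dichloro-1,4-benzoquinone (HCl cat., THF, rt) to give 2,5-dichloro-3-(1H-indol-3-yl)benzene-1,4-diol F2, which DDQ reoxidises in the same flask to 2,5-dichloro-3-(1H-indol-3-yl)-1,4-benzoquinone F3. The same addition with F1 gives 2,5-dichloro-3-(1H-indol-3-yl)-6-[5-(3-methylbut-2-enyl)-1H-indol-3-yl]benzene-1,4-diol F4, reoxidised by DDQ to 2,5-dichloro-3-(1H-indol-3-yl)-6-[5-(3-methylbut-2-enyl)-1H-indol-3-yl]-1,4-benzoquinone F5. Hydrolysis of the two vinylogous acid chlorides (NaOH, aq. MeOH, reflux; then HCl) comes back to the route at 13.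

Step 3. Proton transfer from the ester CH2, or incomplete removal of the N–H, may quench the phosphonate carbanion faster than acyl transfer, so that the ester is returned. The fallback replaces acyl substitution by carbonyl addition and oxidation. It sets out from ester 4, which i-Bu2AlH (2.2 equiv, CH2Cl2, −78 °C) should reduce to 2-[5-(3-methylbut-2-enyl)-1H-indol-3-yl]acetaldehyde F6, used at once. Addition of lithiated 5 (2.2 equiv, THF, −78 °C, quenched cold with AcOH) should give diethyl {2-hydroxy-3-[5-(3-methylbut-2-enyl)-1H-indol-3-yl]-1-(tetrahydro-2H-pyran-2-yloxy)propyl}phosphonate F7. Oxidation of the carbinol with Dess–Martin periodinane (NaHCO3, CH2Cl2, 0 °C) comes back to the route at 6.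

Step 7. Reoxidation of the electron-rich tetrol by traces of air during the slow fourfold alkylation, or incomplete alkylation of the hindered hydroxyls, would leave partly methylated material. The fallback inverts the order of alkylation and reduction so that the tetrol is never formed. It sets out from 13, whose two vinylogous-acid hydroxyls are methylated first (Me3SiCHN2, MeOH–CH2Cl2, rt) to give air-stable 3-(1H-indol-3-yl)-2,5-dimethoxy-6-[5-(3-methylbut-2-enyl)-1H-indol-3-yl]-1,4-benzoquinone F8. Reduction (Na2S2O4, THF–H2O) then gives the far less oxygen-sensitive 2-(1H-indol-3-yl)-3,6-dimethoxy-5-[5-(3-methylbut-2-enyl)-1H-indol-3-yl]benzene-1,4-diol F9. Methylation of its two remaining hydroxyls (Me2SO4, K2CO3, acetone, reflux) comes back to the route at 15.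

Further compounds

F1 | step 6 | 5-(3-methylbut-2-enyl)-1H-indole | CC(C)=CCc1ccc2[nH]ccc2c1
F2 | step 6 | 2,5-dichloro-3-(1H-indol-3-yl)benzene-1,4-diol | Oc1cc(Cl)c(O)c(-c2c[nH]c3ccccc23)c1Cl
F3 | step 6 | 2,5-dichloro-3-(1H-indol-3-yl)-1,4-benzoquinone | O=C1C(Cl)=C(c2c[nH]c3ccccc23)C(=O)C(Cl)=C1
F4 | step 6 | 2,5-dichloro-3-(1H-indol-3-yl)-6-[5-(3-methylbut-2-enyl)-1H-indol-3-yl]benzene-1,4-diol | Oc1c(Cl)c(-c2c[nH]c3ccccc23)c(O)c(Cl)c1-c1c[nH]c2ccc(CC=C(C)C)cc12
F5 | step 6 | 2,5-dichloro-3-(1H-indol-3-yl)-6-[5-(3-methylbut-2-enyl)-1H-indol-3-yl]-1,4-benzoquinone | O=C1C(Cl)=C(c2c[nH]c3ccccc23)C(=O)C(Cl)=C1c1c[nH]c2ccc(CC=C(C)C)cc12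
F6 | step 3 | 2-[5-(3-methylbut-2-enyl)-1H-indol-3-yl]acetaldehyde | O=CCc1c[nH]c2ccc(CC=C(C)C)cc12
F7 | step 3 | diethyl {2-hydroxy-3-[5-(3-methylbut-2-enyl)-1H-indol-3-yl]-1-(tetrahydro-2H-pyran-2-yloxy)propyl}phosphonate (diastereomer mixture) | CCOP(=O)(OCC)C(OC1CCCCO1)C(O)Cc1c[nH]c2ccc(CC=C(C)C)cc12
F8 | step 7 | 3-(1H-indol-3-yl)-2,5-dimethoxy-6-[5-(3-methylbut-2-enyl)-1H-indol-3-yl]-1,4-benzoquinone | COC1=C(c2c[nH]c3ccccc23)C(=O)C(OC)=C(c2c[nH]c3ccc(CC=C(C)C)cc23)C1=O
F9 | step 7 | 2-(1H-indol-3-yl)-3,6-dimethoxy-5-[5-(3-methylbut-2-enyl)-1H-indol-3-yl]benzene-1,4-diol | COc1c(-c2c[nH]c3ccccc23)c(O)c(OC)c(-c2c[nH]c3ccc(CC=C(C)C)cc23)c1O
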